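**Retrosynthetic overview**

1. Numbering (benzo[7]annulene): C5 spiro carbon, C6 CH2, C7 and C8 CHMe, C9 CHOAc, C9a/C4a the ring A fusion carbons; ring A is the trimethoxybenzene, ring B the dienone. The seven-membered ring is cut at C5–C6 and C9–C9a, leaving a biaryl (rings A and B joined through C4a–C5) and a four-carbon chain C6–C9.
2. Enabling feature: ring B is a dearomatised, symmetric 2,6-dimethoxyphenolate whose para carbon is C5, and C9a is the ring A carbon ortho to the biaryl bond. The biaryl is therefore a 1,3-bis-nucleophile (aryllithium at C9a, phenolate para carbon at C5), and the chain is a 1,4-bis-electrophile (CHO at C9, CH2Br at C6). The symmetry of ring B makes C5 non-stereogenic, and the aldehyde oxygen stays on C9 as the acetate.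
3. Stereochemistry: C7 is bought ((S)-β-methyl-γ-butyrolactone), C8 follows by trans-selective enolate methylation, and C9 is set in the key step by Felkin–Anh addition.
4. Ring order: rings A and B are bought as arenes and joined by a site-selective Suzuki coupling. The seven-membered ring is closed last, in the same flask operation that dearomatises ring B and delivers the target.

Key step: step 7

Assumption: (S)-4-methyldihydrofuran-2(3H)-one is taken as a purchasable single enantiomer; its C4 centre becomes C7 of the target.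

**Route**

Step 1
Reactants: 1 5-bromo-1,2,3-trimethoxybenzene
Product: 2 1-bromo-2-iodo-3,4,5-trimethoxybenzene
Conditions: NIS (1.05 equiv), CF3CO2H (cat.), MeCN, rt
Reagents that add atoms: N-iodosuccinimide, O=C1CCC(=O)N1I
Why: Electrophilic aromatic iodination; the two free positions are equivalent and each is activated by an ortho and a para methoxy group, so a single mono-iodide should result.

Step 2
Reactants: 2 1-bromo-2-iodo-3,4,5-trimethoxybenzene; 3 2,6-dimethoxy-4-(4,4,5,5-tetramethyl-1,3,2-dioxaborolan-2-yl)phenol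
Product: 4 2'-bromo-3,4',5,5',6'-pentamethoxy-[1,1'-biphenyl]-4-ol
Conditions: Pd(PPh3)4 (5 mol %), K2CO3, 1,4-dioxane/H2O, 80 °C
Reagents that add atoms: none
Why: Suzuki–Miyaura coupling; zerovalent palladium inserts into the C–I bond far faster than into the C–Br bond, so ring B should be joined only at the iodinated carbon and the bromide is kept for the key step.

Step 3
Reactants: 4 2'-bromo-3,4',5,5',6'-pentamethoxy-[1,1'-biphenyl]-4-ol
Product: 5 tert-butyl[(2'-bromo-3,4',5,5',6'-pentamethoxy-[1,1'-biphenyl]-4-yl)oxy]dimethylsilane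
Conditions: TBSCl, imidazole, DMF, rt
Reagents that add atoms: tert-butyldimethylsilyl chloride, CC(C)(C)[Si](C)(C)Cl
Why: Standard imidazole-promoted silylation of a phenol; the silyl ether masks the acidic OH during lithiation and later serves as the fluoride-labile trigger.

Step 4
Reactants: 6 (S)-4-methyldihydrofuran-2(3H)-one
Product: 8 (3S,4S)-3,4-dimethyldihydrofuran-2(3H)-one, via lithium enolate 7 (not isolated)
Conditions: LiN(i-Pr)2 (LDA), THF, −78 °C; then MeI, −78 °C
Reagents that add atoms: iodomethane, CI
Why: Alkylation of the lithium enolate of a β-substituted γ-butyrolactone; iodomethane should approach the planar enolate anti to the C4 methyl group, so the new C3 centre is set trans (3S) by substrate control.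

Step 5
Reactants: 8 (3S,4S)-3,4-dimethyldihydrofuran-2(3H)-one
Product: 10 methyl (2S,3S)-4-bromo-2,3-dimethylbutanoate, via dibromoboryl ester 9 (not isolated)
Conditions: BBr3, CH2Cl2, 0 °C to rt; then MeOH, 0 °C
Reagents that add atoms: boron tribromide, BrB(Br)Br; methanol, CO
Why: Lewis-acid-mediated lactone cleavage, in which BBr3 activates the carbonyl, bromide opens the ring by SN2 attack at the CH2–O carbon and methanolysis of the boryl carboxylate gives the ester; neither stereocentre is touched.

Step 6
Reactants: 10 methyl (2S,3S)-4-bromo-2,3-dimethylbutanoate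
Product: 12 (2S,3S)-4-bromo-2,3-dimethylbutanal, via aluminium hemiacetal 11 (not isolated)
Conditions: i-Bu2AlH (1.05 equiv), CH2Cl2, −78 °C; aq. potassium sodium tartrate; used at once
Reagents that add atoms: none
Why: Partial reduction of an ester, in which the tetrahedral aluminium hemiacetal is stable at −78 °C and collapses to the aldehyde only on work-up; the alkyl bromide is inert to the hydride at this temperature and the α-centre is not exposed to base.

Step 7
Reactants: 5 tert-butyl[(2'-bromo-3,4',5,5',6'-pentamethoxy-[1,1'-biphenyl]-4-yl)oxy]dimethylsilane; 12 (2S,3S)-4-bromo-2,3-dimethylbutanal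
Product: 17 (7R,8S,9R)-2,3,3',4,5'-pentamethoxy-7,8-dimethyl-4'-oxo-6,7,8,9-tetrahydrospiro[benzo[7]annulene-5,1'-cyclohexane]-2',5'-dien-9-yl acetate (the target), via aryllithium 13 (not isolated), via lithium alkoxide 14 (not isolated), via bromo acetate 15 (not isolated), via caesium phenolate 16 (not isolated)
Conditions: t-BuLi (2.0 equiv), THF, −78 °C; then 12, −78 °C; then Ac2O (1.2 equiv), −78 to 0 °C; then DMF (dilution to 0.005 M, degassed), CsF (3 equiv), 60 °C
Reagents that add atoms: acetic anhydride, CC(=O)OC(C)=O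
Why: Proposed new method: a formal (3+4) annulation in which the biaryl acts as a 1,3-bis-nucleophile (aryllithium carbon of ring A, then the para carbon of the ring B phenolate) and 12 as a 1,4-bis-electrophile (CHO, then CH2Br); the closest known reaction types are aryllithium addition to an α-branched aldehyde followed by in situ O-acylation and the Winstein–Masamune intramolecular para-C-alkylation of phenolates to spirocyclohexadienones, which have not been merged in one flask nor used to close a seven-membered ring across a biaryl. Bromine–lithium exchange gives 13, which should add to 12 under Felkin–Anh control (sec-alkyl group anti to the incoming aryl, attack past the α-hydrogen), so the new C9 centre (9R, oxygen syn to the C8 methyl in the extended chain, trans in the ring) is dictated by the adjacent C8 centre, and the bulk of the ortho-arylated nucleophile should reinforce this preference. Acetic anhydride caps alkoxide 14 at −78 °C before it can displace the γ-bromide (5-exo-tet tetrahydrofuran formation) and at the same time installs the acetate of the target. Fluoride then cleaves the aryl silyl ether, and phenolate 16 closes the seven-membered ring by SN2 attack of its para carbon on the primary bromide (7-exo-tet, dearomative spiroalkylation), which creates the quaternary spiro carbon and the cross-conjugated dienone at once. Regioselectivity is secured by the substrate, because the phenolate oxygen cannot reach C6, both ortho carbons carry methoxy groups and lie out of reach, and the twisted biaryl points the p-orbital of the para carbon at the side chain; as ring B is symmetric the spiro carbon is not stereogenic, so no facial selectivity is needed there. High dilution should suppress intermolecular O-alkylation, the main competitor.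

**Compound list**

1 | 5-bromo-1,2,3-trimethoxybenzene | COc1cc(Br)cc(OC)c1OC | starting material
2 | 1-bromo-2-iodo-3,4,5-trimethoxybenzene | COc1cc(Br)c(I)c(OC)c1OC | intermediate
3 | 2,6-dimethoxy-4-(4,4,5,5-tetramethyl-1,3,2-dioxaborolan-2-yl)phenol | COc1cc(cc(OC)c1O)B1OC(C)(C)C(C)(C)O1 | starting material
4 | 2'-bromo-3,4',5,5',6'-pentamethoxy-[1,1'-biphenyl]-4-ol | COc1cc(Br)c(c(OC)c1OC)-c1cc(OC)c(O)c(OC)c1 | intermediate
5 | tert-butyl[(2'-bromo-3,4',5,5',6'-pentamethoxy-[1,1'-biphenyl]-4-yl)oxy]dimethylsilane | COc1cc(Br)c(c(OC)c1OC)-c1cc(OC)c(O[Si](C)(C)C(C)(C)C)c(OC)c1 | intermediate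
6 | (S)-4-methyldihydrofuran-2(3H)-one | O1C[C@@H](C)CC1=O | starting material
7 | lithium (S)-4-methyl-4,5-dihydrofuran-2-olate (lithium enolate of 6) | O1C[C@@H](C)C=C1O[Li] | intermediate
8 | (3S,4S)-3,4-dimethyldihydrofuran-2(3H)-one (trans) | O1C[C@@H](C)[C@H](C)C1=O | intermediate
9 | dibromoboryl (2S,3S)-4-bromo-2,3-dimethylbutanoate | BrC[C@@H](C)[C@H](C)C(=O)OB(Br)Br | intermediate
10 | methyl (2S,3S)-4-bromo-2,3-dimethylbutanoate | BrC[C@@H](C)[C@H](C)C(=O)OC | intermediate
11 | [(2S,3S)-4-bromo-1-methoxy-2,3-dimethylbutoxy]bis(2-methylpropyl)alumane (aluminium hemiacetal, C1 epimers) | BrC[C@@H](C)[C@H](C)C(OC)O[Al](CC(C)C)CC(C)C | intermediate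
12 | (2S,3S)-4-bromo-2,3-dimethylbutanal | BrC[C@@H](C)[C@H](C)C=O | intermediate
13 | [2-(4-{[tert-butyl(dimethyl)silyl]oxy}-3,5-dimethoxyphenyl)-3,4,5-trimethoxyphenyl]lithium | COc1cc([Li])c(c(OC)c1OC)-c1cc(OC)c(O[Si](C)(C)C(C)(C)C)c(OC)c1 | intermediate
14 | lithium (1R,2S,3S)-4-bromo-1-[2-(4-{[tert-butyl(dimethyl)silyl]oxy}-3,5-dimethoxyphenyl)-3,4,5-trimethoxyphenyl]-2,3-dimethylbutan-1-olate | BrC[C@@H](C)[C@H](C)[C@@H](O[Li])c1cc(OC)c(OC)c(OC)c1-c1cc(OC)c(O[Si](C)(C)C(C)(C)C)c(OC)c1 | intermediate
15 | (1R,2S,3S)-4-bromo-1-[2-(4-{[tert-butyl(dimethyl)silyl]oxy}-3,5-dimethoxyphenyl)-3,4,5-trimethoxyphenyl]-2,3-dimethylbutyl acetate | BrC[C@@H](C)[C@H](C)[C@@H](OC(C)=O)c1cc(OC)c(OC)c(OC)c1-c1cc(OC)c(O[Si](C)(C)C(C)(C)C)c(OC)c1 | intermediate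
16 | caesium 4-{6-[(1R,2S,3S)-1-acetoxy-4-bromo-2,3-dimethylbutyl]-2,3,4-trimethoxyphenyl}-2,6-dimethoxyphenolate | BrC[C@@H](C)[C@H](C)[C@@H](OC(C)=O)c1cc(OC)c(OC)c(OC)c1-c1cc(OC)c([O-])c(OC)c1.[Cs+] | intermediate
17 | (7R,8S,9R)-2,3,3',4,5'-pentamethoxy-7,8-dimethyl-4'-oxo-6,7,8,9-tetrahydrospiro[benzo[7]annulene-5,1'-cyclohexane]-2',5'-dien-9-yl acetate | COC1=CC2(C=C(OC)C1=O)C[C@@H](C)[C@H](C)[C@@H](OC(C)=O)c1cc(OC)c(OC)c(OC)c12 | target

**Step count and risks**

Total steps: 7. Longest linear sequence: 4 steps (1 → 2 → 4 → 5 → 17, or 6 → 8 → 10 → 12 → 17).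

Steps most likely to fail:

Step 7 (proposed new method). The seven-membered SN2 closure at a β-branched primary carbon may be too slow, so that intermolecular O-alkylation, oligomerisation or E2 loss of HBr takes over. Facial selectivity in the aldehyde addition may also be only moderate, and tetrahydrofuran formation can intervene if acetylation lags. The fallback sets out from 12 and 1, uses known chemistry throughout and comes back to the route at 17; it forms the C4a–C5 bond last instead of C5–C6. Bromide 1 is lithiated (n-BuLi, THF, −78 °C) and added to aldehyde 12, and the alkoxide is acetylated in the flask (Ac2O) to give (1R,2S,3S)-4-bromo-2,3-dimethyl-1-(3,4,5-trimethoxyphenyl)butyl acetate F1; the minor C1 epimer would be removed here. Purchased 4-bromo-2,6-dimethoxyphenol (COc1cc(Br)cc(OC)c1O) is silylated (TBSCl, imidazole, DMF) to (4-bromo-2,6-dimethoxyphenoxy)(tert-butyl)dimethylsilane F2. Nickel-catalysed reductive cross-electrophile coupling of F1 and F2 (NiI2, 4,4'-di-tert-butyl-2,2'-bipyridine, Zn, NaI, DMA, 60 °C) should give (1R,2S,3R)-4-(4-{[tert-butyl(dimethyl)silyl]oxy}-3,5-dimethoxyphenyl)-2,3-dimethyl-1-(3,4,5-trimethoxyphenyl)butyl acetate F3. Desilylation (Bu4NF, AcOH, THF, 0 °C) gives (1R,2S,3R)-4-(4-hydroxy-3,5-dimethoxyphenyl)-2,3-dimethyl-1-(3,4,5-trimethoxyphenyl)butyl acetate F4. Oxidative dearomative spirocyclisation of F4 with PhI(OCOCF3)2 in CF3CH2OH at −40 °C (phenol oxidised to the phenoxonium ion, attack of the ring A ortho carbon on its para carbon) should then give 17.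

Step 2. Transmetalation at the doubly ortho-substituted iodide may be slow, the electron-rich phenol boronate may protodeboronate, and some insertion into the C–Br bond would erode site selectivity. The fallback reverses the polarity of the coupling, sets out from 2 and comes back at 5, replacing steps 2 and 3. Iodine–magnesium exchange on 2 (i-PrMgCl·LiCl, THF, −40 °C) gives (6-bromo-2,3,4-trimethoxyphenyl)magnesium chloride F5, which is transmetalated with ZnCl2 to (6-bromo-2,3,4-trimethoxyphenyl)zinc chloride F6. Purchased 2,6-dimethoxyphenol (COc1cccc(OC)c1O) is iodinated at the para position (NIS, MeCN, 0 °C) to 4-iodo-2,6-dimethoxyphenol F7 and silylated (TBSCl, imidazole) to tert-butyl(4-iodo-2,6-dimethoxyphenoxy)dimethylsilane F8. Negishi coupling of F6 with F8 (Pd2(dba)3, SPhos, THF, rt to 50 °C) should engage only the aryl iodide and give 5 directly.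

Step 5. Ring opening at the β-branched CH2–O carbon may be incomplete, the γ-bromo ester may relactonise on warming with loss of bromomethane, and the α-centre may epimerise under the strongly acidic conditions. The fallback opens the lactone at the acyl carbon instead, sets out from 8 and comes back at 12, replacing steps 5 and 6. Aminolysis of 8 (AlMe3, MeNH(OMe)·HCl, CH2Cl2, 0 °C to rt) gives (2S,3S)-4-hydroxy-N-methoxy-N,2,3-trimethylbutanamide F9. Appel bromination (CBr4, PPh3, CH2Cl2, 0 °C) under neutral conditions gives (2S,3S)-4-bromo-N-methoxy-N,2,3-trimethylbutanamide F10, and reduction with i-Bu2AlH (THF, −78 °C) should release 12 on work-up.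

**Further compounds**

F1 | step 7 | (1R,2S,3S)-4-bromo-2,3-dimethyl-1-(3,4,5-trimethoxyphenyl)butyl acetate | BrC[C@@H](C)[C@H](C)[C@@H](OC(C)=O)c1cc(OC)c(OC)c(OC)c1
F2 | step 7 | (4-bromo-2,6-dimethoxyphenoxy)(tert-butyl)dimethylsilane | COc1cc(Br)cc(OC)c1O[Si](C)(C)C(C)(C)C
F3 | step 7 | (1R,2S,3R)-4-(4-{[tert-butyl(dimethyl)silyl]oxy}-3,5-dimethoxyphenyl)-2,3-dimethyl-1-(3,4,5-trimethoxyphenyl)butyl acetate | COc1cc(C[C@@H](C)[C@H](C)[C@@H](OC(C)=O)c2cc(OC)c(OC)c(OC)c2)cc(OC)c1O[Si](C)(C)C(C)(C)C
F4 | step 7 | (1R,2S,3R)-4-(4-hydroxy-3,5-dimethoxyphenyl)-2,3-dimethyl-1-(3,4,5-trimethoxyphenyl)butyl acetate | COc1cc(C[C@@H](C)[C@H](C)[C@@H](OC(C)=O)c2cc(OC)c(OC)c(OC)c2)cc(OC)c1O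
F5 | step 2 | (6-bromo-2,3,4-trimethoxyphenyl)magnesium chloride | COc1cc(Br)c([Mg]Cl)c(OC)c1OC
F6 | step 2 | (6-bromo-2,3,4-trimethoxyphenyl)zinc chloride | COc1cc(Br)c([Zn]Cl)c(OC)c1OC
F7 | step 2 | 4-iodo-2,6-dimethoxyphenol | COc1cc(I)cc(OC)c1O
F8 | step 2 | tert-butyl(4-iodo-2,6-dimethoxyphenoxy)dimethylsilane | COc1cc(I)cc(OC)c1O[Si](C)(C)C(C)(C)C
F9 | step 5 | (2S,3S)-4-hydroxy-N-methoxy-N,2,3-trimethylbutanamide | OC[C@@H](C)[C@H](C)C(=O)N(C)OC
F10 | step 5 | (2S,3S)-4-bromo-N-methoxy-N,2,3-trimethylbutanamide | BrC[C@@H](C)[C@H](C)C(=O)N(C)OC
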